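The readings were computed from invented constants; the scatter is artificial.

3 questions stood open on one flask, and I took them together as one decision: what to change in the next run.

| setting | epsilon | beta | flask |
|---|---|---|---|
| G | 0.13 M | 0.30 M | 0.20 M |
| X | 22 mM (held) | 22 mM (held) | 22 mM (held) |
| remark | run made earlier | run made earlier |  |
| time |  |  | 50 min |

- epsilon (time / min: Z / %): 10.0: 4.2; 20.0: 10.0; 30.0: 20.7; 40.0: 28.6
- beta (time / min: Z / %): 5.00: 1.3; 15.0: 2.9; 25.0: 6.1; 40.0: 13.4

(each reading ± 1 percentage point)

- percentages count the G that a species holds: one D counts as two
- solid, in amounts per volume of the solution: G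
- at the start none of L is dissolved
- on the list of suspects stand: X <-> L; L <-> E; G <-> J; J + L -> Z; 2 J -> D
- at the start none of G is in solution

1. how much Z there is at 50 min, in percent of the G charged
2. the change that raises the amount of Z at 50 min, in percent of the G charged most ("none" if none brings more than 2 percentage points) (Friday's / Saturday's / Thursday's / Wednesday's / none)
3. amount of Z at 50 min, in percent of the G charged, after Friday's

- Friday's: doubling the solubility of G, all else as stated
- Saturday's: doubling the transfer coefficient of X, all else as stated
- Thursday's: doubling the saturation concentration of X, all else as stated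
- Wednesday's: doubling the dissolution coefficient of G, all else as stated

- I worked in logarithms and first asked what the G charge is worth. At 40.0 min the epsilon run held cZ = 37.2 mM and the beta run 40.2 mM, so 2.31 times the G gave a charge power of only 0.0934.
- In the epsilon run, Z rose with a power of 1.38 between 10.0 min and 40.0 min. In the beta run the power was 1.56 between 15.0 min and 40.0 min; I passed over its reading of 1.3% at 5.00 min, which stands close to the scatter of 1 percentage point.
- Their mean is what I carried: the time power, the step in the logarithm of cZ per step in the logarithm of time, 1.47. It lies above one, so the readings show an induction period.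
- For the asked flask, the charge power put cZ at 38.7 mM at 40.0 min, and the time power carried it to 53.7 mM at 50 min, which is 26.9% of the G charged.
- The charge power sits far below the time power, so the G side looked poor. I valued Friday's like a doubling of the charge, at 28.7%, and put Wednesday's no higher.
- I therefore kept the G charge and chose to change the X side. Of its two changes I took Thursday's, which raises the ceiling of cL, whereas Saturday's leaves the saturation at 22 mM.
- The forecast gave 25%, and 35% after Friday's, which is higher than my figure; it chose Thursday's on the ground that “Raising the X saturation lifts L whichever regime holds”.
- The flask gave 24.5%, and 30.0% after Friday's. The best change was Thursday's, worth 19 points, against 8.6 points for Saturday's, 5.5 points for Friday's and 5.3 points for Wednesday's.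

    X ⇌ L, rate k1*(csat - [L]) (kL = 0.111 min⁻¹)
    L ⇌ E (K = 44.7, k = 0.0409 min⁻¹)
    G ⇌ J, rate k3*(cs3 - [J]) while solid is left; crystals form when [J] > cs3 (solubility = 0.160 M, k = 0.0267 min⁻¹)
    J + L → Z (k = 2.38 L mol⁻¹ min⁻¹)
    2 J → D (k = 0.166 L mol⁻¹ min⁻¹)

- I took the time power from this result back to the neighbouring flask, the same charge stopped at 12 min. Scaling 24.5% by the ratio of the times raised to 1.47 gave 3.01% of the G charged. That neighbouring flask held 2.68% as Z and 1.10% as D, with 96% of the charged G still there, solid or dissolved.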